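Numbering of the only non-aromatic ring: C1 (CH3), C2 (=CH), C3 (aryl, which is C3' of the intact chalcone), C4 (aroyl), C5 (2,4-dihydroxyphenyl), C6 (CH2). The enabling feature is that the ring alkene C1=C2 lies opposite the vicinal C4-aroyl/C5-aryl pair. The ring is therefore the Cα=Cβ bond of a 2'-hydroxychalcone laid across a 1-aryl-3-methylbuta-1,3-diene.
Cuts: first C3–C4 and C5–C6 together (retro-[4+2]), giving two free tetrahydroxychalcones that differ by two hydrogens in the C5 side chain. Next, in each, the C3'–alkenyl bond (Suzuki–Miyaura) back to one common 3'-iodochalcone, and finally its Cα=Cβ bond (Claisen–Schmidt).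
Forward: all aromatic rings are bought. 2,4-Dihydroxyacetophenone is iodinated and condensed with 2,4-dihydroxybenzaldehyde (as MOM ethers), and MOM is exchanged for base-labile acetate. The iodide is then coupled divergently with an alkenyl and a dienyl boronate, both products are methanolysed, and the cyclohexene is closed last.
Stereochemistry: the (E)-alkenes come from the aldol condensation and from syn-hydroboration, and C4/C5 trans is copied from the (E)-enone. C3/C4 cis (endo) and the absolute sense (3S,4R,5S) come from an FAD-dependent intermolecular Diels–Alderase acting on the two unprotected partners.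

Key step: step 13

Assumption: the given cis,trans (3S,4R,5S) configuration is taken to be that of the natural endo series of mulberry-type adducts, which the endo-selective Morus alba Diels–Alderase (MaDA) delivers. The recombinant enzyme, obtained by heterologous expression, is treated as a catalyst.

Step 1
Reactants: 1 2,4-dihydroxyacetophenone
Product: 2 1-(2,4-dihydroxy-3-iodophenyl)ethan-1-one
Conditions: I2 (0.4 equiv), HIO3 (0.2 equiv), EtOH/H2O, 40 °C
Reagents that add atoms: iodine, II; iodic acid, O=I(=O)O
Why: Electrophilic aromatic iodination with I2/HIO3, which uses all the iodine, should take C3, the position ortho to both hydroxyl groups that this reagent pair prefers in resacetophenones, and the acetyl group should stop the reaction at the mono-iodide.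

Step 2
Reactants: 2 1-(2,4-dihydroxy-3-iodophenyl)ethan-1-one
Product: 3 1-[2-hydroxy-3-iodo-4-(methoxymethoxy)phenyl]ethan-1-one
Conditions: MOMCl (1.1 equiv), K2CO3, acetone, rt
Reagents that add atoms: chloromethyl methyl ether, COCCl
Why: In this Williamson-type O-alkylation the 2-OH is locked in a hydrogen bond to the ketone and is not engaged by K2CO3, so only the 4-OH should be protected.

Step 3
Reactants: 4 2,4-dihydroxybenzaldehyde
Product: 5 2,4-bis(methoxymethoxy)benzaldehyde
Conditions: NaH, MOMCl, DMF, 0 °C to rt
Reagents that add atoms: chloromethyl methyl ether, COCCl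
Why: Full deprotonation with NaH overrides the hydrogen bond of the 2-OH, so Williamson-type O-alkylation should occur at both phenoxides.

Step 4
Reactants: 3 1-[2-hydroxy-3-iodo-4-(methoxymethoxy)phenyl]ethan-1-one; 5 2,4-bis(methoxymethoxy)benzaldehyde
Product: 6 (E)-3-[2,4-bis(methoxymethoxy)phenyl]-1-[2-hydroxy-3-iodo-4-(methoxymethoxy)phenyl]prop-2-en-1-one
Conditions: KOH, EtOH/H2O, rt
Reagents that add atoms: none
Why: Claisen–Schmidt condensation of a methyl ketone with a non-enolisable aldehyde, followed by E1cB loss of water, should give the thermodynamically favoured (E)-enone, and the MOM ethers and the aryl iodide are inert to KOH.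

Step 5
Reactants: 6 (E)-3-[2,4-bis(methoxymethoxy)phenyl]-1-[2-hydroxy-3-iodo-4-(methoxymethoxy)phenyl]prop-2-en-1-one
Product: 7 (E)-1-(2,4-dihydroxy-3-iodophenyl)-3-(2,4-dihydroxyphenyl)prop-2-en-1-one
Conditions: HCl (cat.), MeOH, 50 °C, dark
Reagents that add atoms: none
Why: Acid-catalysed transacetalisation to methanol removes the three MOM groups before any acid-sensitive side chain is present, and any flavylium ion formed from the 2-hydroxychalcone should revert to the (E)-chalcone when the mixture is brought to pH 5–6 on work-up.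

Step 6
Reactants: 7 (E)-1-(2,4-dihydroxy-3-iodophenyl)-3-(2,4-dihydroxyphenyl)prop-2-en-1-one
Product: 8 (E)-1-(2,4-diacetoxy-3-iodophenyl)-3-(2,4-diacetoxyphenyl)prop-2-en-1-one
Conditions: Ac2O, pyridine, DMAP (cat.), CH2Cl2, 0 °C to rt
Reagents that add atoms: acetic anhydride, CC(=O)OC(C)=O
Why: DMAP-catalysed O-acylation should also reach the hindered, chelated 2'-OH, and the acetates mask the acidic phenols for the coupling yet leave later under the mild basic conditions that the diene tolerates.

Step 7
Reactants: 9 3-methylbut-1-yne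
Product: 10 (E)-4,4,5,5-tetramethyl-2-(3-methylbut-1-en-1-yl)-1,3,2-dioxaborolane
Conditions: HBpin, Cp2Zr(H)Cl (cat.), Et3N (cat.), neat, sealed tube, rt to 40 °C
Reagents that add atoms: pinacolborane, CC1(C)OBOC1(C)C
Why: Zirconocene-hydride-catalysed hydroboration of a terminal alkyne is a syn, anti-Markovnikov addition and should therefore give only the (E)-alkenyl boronate.

Step 8
Reactants: 8 (E)-1-(2,4-diacetoxy-3-iodophenyl)-3-(2,4-diacetoxyphenyl)prop-2-en-1-one; 10 (E)-4,4,5,5-tetramethyl-2-(3-methylbut-1-en-1-yl)-1,3,2-dioxaborolane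
Product: 11 (E)-1-{2,4-diacetoxy-3-[(E)-3-methylbut-1-en-1-yl]phenyl}-3-(2,4-diacetoxyphenyl)prop-2-en-1-one
Conditions: Pd(OAc)2 (cat.), SPhos (cat.), K3PO4 (anhydrous), toluene, 60 °C; aqueous work-up
Reagents that add atoms: none
Why: Suzuki–Miyaura coupling proceeds with retention of the alkene geometry, the bulky electron-rich phosphine on zerovalent palladium handles the doubly ortho-substituted iodide, and the anhydrous phosphate in toluene should spare the aryl acetates.

Step 9
Reactants: 11 (E)-1-{2,4-diacetoxy-3-[(E)-3-methylbut-1-en-1-yl]phenyl}-3-(2,4-diacetoxyphenyl)prop-2-en-1-one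
Product: 12 (E)-1-{2,4-dihydroxy-3-[(E)-3-methylbut-1-en-1-yl]phenyl}-3-(2,4-dihydroxyphenyl)prop-2-en-1-one (dienophile)
Conditions: K2CO3, MeOH, 0 °C, Ar; AcOH quench
Reagents that add atoms: none
Why: Aryl acetates are activated esters that undergo base-mediated transesterification with methanol at low temperature, where chalcone–flavanone isomerisation should remain slow.

Step 10
Reactants: 13 2-methylbut-1-en-3-yne
Product: 14 (E)-4,4,5,5-tetramethyl-2-(3-methylbuta-1,3-dien-1-yl)-1,3,2-dioxaborolane
Conditions: HBpin, Cp2Zr(H)Cl (cat.), Et3N (cat.), neat, sealed tube, rt to 40 °C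
Reagents that add atoms: pinacolborane, CC1(C)OBOC1(C)C
Why: The same catalysed syn hydroboration is chemoselective for the terminal alkyne over the 1,1-disubstituted alkene and should give the (E)-dienyl boronate.

Step 11
Reactants: 8 (E)-1-(2,4-diacetoxy-3-iodophenyl)-3-(2,4-diacetoxyphenyl)prop-2-en-1-one; 14 (E)-4,4,5,5-tetramethyl-2-(3-methylbuta-1,3-dien-1-yl)-1,3,2-dioxaborolane
Product: 15 (E)-1-{2,4-diacetoxy-3-[(E)-3-methylbuta-1,3-dien-1-yl]phenyl}-3-(2,4-diacetoxyphenyl)prop-2-en-1-one
Conditions: Pd(OAc)2 (cat.), SPhos (cat.), K3PO4 (anhydrous), toluene, 60 °C, dark; aqueous work-up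
Reagents that add atoms: none
Why: Suzuki–Miyaura coupling with retention of the (E)-geometry installs the dehydroprenyl diene in its storable acetate-protected form, at a temperature below that at which thermal self-cycloaddition should set in.

Step 12
Reactants: 15 (E)-1-{2,4-diacetoxy-3-[(E)-3-methylbuta-1,3-dien-1-yl]phenyl}-3-(2,4-diacetoxyphenyl)prop-2-en-1-one
Product: 16 (E)-1-{2,4-dihydroxy-3-[(E)-3-methylbuta-1,3-dien-1-yl]phenyl}-3-(2,4-dihydroxyphenyl)prop-2-en-1-one (diene, used at once)
Conditions: K2CO3, degassed MeOH, 0 °C, Ar, dark; AcOH quench; extractive work-up below rt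
Reagents that add atoms: none
Why: Base-mediated methanolysis of the aryl acetates avoids the strong acid that would ionise the o-hydroxyaryl diene towards a chromene, and the weak-acid quench and immediate use should limit oxidation and oligomerisation.

Step 13
Reactants: 12 (E)-1-{2,4-dihydroxy-3-[(E)-3-methylbut-1-en-1-yl]phenyl}-3-(2,4-dihydroxyphenyl)prop-2-en-1-one (dienophile); 16 (E)-1-{2,4-dihydroxy-3-[(E)-3-methylbuta-1,3-dien-1-yl]phenyl}-3-(2,4-dihydroxyphenyl)prop-2-en-1-one (diene)
Product: 17 artonin C, (3S,4R,5S) in the ring numbering above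
Conditions: MaDA (recombinant FAD-dependent Diels–Alderase of Morus alba, cat.), 12 (3 equiv), 16 fed in portions as DMSO solution, Tris·HCl buffer pH 8.0/DMSO 9:1, 37 °C, Ar, dark
Reagents that add atoms: none
Why: The enzyme, an FAD-dependent berberine-bridge-enzyme-like pericyclase whose oxidised flavin shapes the pocket but takes no part in redox chemistry, should bind enone 12 by hydrogen bonds to its chelated 2'-OH/C=O unit (lowering the LUMO) and hold the s-cis butadiene of 16 over Cα=Cβ, so that a concerted, asynchronous, normal-electron-demand [4+2] cycloaddition forms C3–C4 and C5–C6 in one event. The closest known reaction type is the Diels–Alderase-catalysed intermolecular cycloaddition of free 2'-hydroxychalcones carrying a C5 side chain at C3' with dehydroprenyl-arene dienes, chalcone-derived dienes included, from which the present pair differs only in the position of one side-chain double bond. The single new ring, the six-membered carbocycle C1–C6, is closed by an untethered suprafacial–suprafacial [4π+2π] addition that leaves the new alkene at C1=C2. C4 and C5 become trans because the (E)-geometry of the enone is transferred stereospecifically, C3 and C4 become cis because the (E)-aryl terminus of the diene meets the aroyl group in the endo orientation enforced by the pocket, and the absolute sense (3S,4R,5S) follows from the one pair of prochiral faces that the chiral pocket allows to meet. Regioselectivity (aryl at C3 next to aroyl at C4, methyl at C1 para to C4) is inherent in the substrates, since the unsubstituted CH2 terminus of the 1-aryl-3-methyldiene carries the largest HOMO coefficient and bonds to the electrophilic Cβ. Chemoselectivity is the critical need because 16 carries the same enone as 12: an excess of 12 and portionwise feeding of 16 should keep the dienophile site filled by 12, the 3-methylbut-1-enyl group of 12 has no second conjugated alkene outside the arene and cannot act as a diene, and the uncatalysed background should be negligible at this dilution and temperature.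

Compound list
1 | 2,4-dihydroxyacetophenone | CC(=O)c1ccc(O)cc1O | starting material
2 | 1-(2,4-dihydroxy-3-iodophenyl)ethan-1-one | CC(=O)c1ccc(O)c(I)c1O | intermediate
3 | 1-[2-hydroxy-3-iodo-4-(methoxymethoxy)phenyl]ethan-1-one | CC(=O)c1ccc(OCOC)c(I)c1O | intermediate
4 | 2,4-dihydroxybenzaldehyde | O=Cc1ccc(O)cc1O | starting material
5 | 2,4-bis(methoxymethoxy)benzaldehyde | COCOc1ccc(C=O)c(OCOC)c1 | intermediate
6 | (E)-3-[2,4-bis(methoxymethoxy)phenyl]-1-[2-hydroxy-3-iodo-4-(methoxymethoxy)phenyl]prop-2-en-1-one | COCOc1ccc(/C=C/C(=O)c2ccc(OCOC)c(I)c2O)c(OCOC)c1 | intermediate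
7 | (E)-1-(2,4-dihydroxy-3-iodophenyl)-3-(2,4-dihydroxyphenyl)prop-2-en-1-one | O=C(/C=C/c1ccc(O)cc1O)c1ccc(O)c(I)c1O | intermediate
8 | (E)-1-(2,4-diacetoxy-3-iodophenyl)-3-(2,4-diacetoxyphenyl)prop-2-en-1-one | CC(=O)Oc1ccc(/C=C/C(=O)c2ccc(OC(C)=O)c(I)c2OC(C)=O)c(OC(C)=O)c1 | intermediate
9 | 3-methylbut-1-yne | CC(C)C#C | starting material
10 | (E)-4,4,5,5-tetramethyl-2-(3-methylbut-1-en-1-yl)-1,3,2-dioxaborolane | CC(C)/C=C/B1OC(C)(C)C(C)(C)O1 | intermediate
11 | (E)-1-{2,4-diacetoxy-3-[(E)-3-methylbut-1-en-1-yl]phenyl}-3-(2,4-diacetoxyphenyl)prop-2-en-1-one | CC(C)/C=C/c1c(OC(C)=O)ccc(C(=O)/C=C/c2ccc(OC(C)=O)cc2OC(C)=O)c1OC(C)=O | intermediate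
12 | (E)-1-{2,4-dihydroxy-3-[(E)-3-methylbut-1-en-1-yl]phenyl}-3-(2,4-dihydroxyphenyl)prop-2-en-1-one | CC(C)/C=C/c1c(O)ccc(C(=O)/C=C/c2ccc(O)cc2O)c1O | intermediate
13 | 2-methylbut-1-en-3-yne | CC(=C)C#C | starting material
14 | (E)-4,4,5,5-tetramethyl-2-(3-methylbuta-1,3-dien-1-yl)-1,3,2-dioxaborolane | CC(=C)/C=C/B1OC(C)(C)C(C)(C)O1 | intermediate
15 | (E)-1-{2,4-diacetoxy-3-[(E)-3-methylbuta-1,3-dien-1-yl]phenyl}-3-(2,4-diacetoxyphenyl)prop-2-en-1-one | CC(=C)/C=C/c1c(OC(C)=O)ccc(C(=O)/C=C/c2ccc(OC(C)=O)cc2OC(C)=O)c1OC(C)=O | intermediate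
16 | (E)-1-{2,4-dihydroxy-3-[(E)-3-methylbuta-1,3-dien-1-yl]phenyl}-3-(2,4-dihydroxyphenyl)prop-2-en-1-one | CC(=C)/C=C/c1c(O)ccc(C(=O)/C=C/c2ccc(O)cc2O)c1O | intermediate
17 | artonin C, (E)-1-{3-[(1S,5S,6R)-6-{2,4-dihydroxy-3-[(E)-3-methylbut-1-en-1-yl]benzoyl}-5-(2,4-dihydroxyphenyl)-3-methylcyclohex-2-en-1-yl]-2,4-dihydroxyphenyl}-3-(2,4-dihydroxyphenyl)prop-2-en-1-one | CC1=C[C@H](c2c(O)ccc(C(=O)/C=C/c3ccc(O)cc3O)c2O)[C@H](C(=O)c2ccc(O)c(/C=C/C(C)C)c2O)[C@@H](c2ccc(O)cc2O)C1 | target

Total step count: 13.
Longest linear sequence: 8 steps (1, 2, 4, 5, 6, 11, 12, 13; the branch through steps 8 and 9 is equally long).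

Steps most likely to fail

**Step 13.**
- Risk: the pocket may bind the conjugated 3-methylbut-1-enyl side chain poorly. Self-cycloaddition of the diene partner through its own enone, or a second addition to the enone that remains in the product, may compete with the cross reaction.
- The fallback sets out from 12 and 15 and comes back at 17.
- Compound 12 is acetylated with three equivalents of Ac2O in pyridine/CH2Cl2 at 0 °C without DMAP. The chelated 2'-OH stays free, giving (E)-1-{4-acetoxy-2-hydroxy-3-[(E)-3-methylbut-1-en-1-yl]phenyl}-3-(2,4-diacetoxyphenyl)prop-2-en-1-one F1.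
- This enone is bound through its 2'-O/C=O chelate to the stoichiometric chiral borate made from BH3·THF, AcOH and VANOL. (R)-VANOL is the first choice. Both antipodes are sold, and the sense of induction has to be checked against the chiroptical data of the natural product.
- The complex is treated with the fully acetylated diene 15, whose own enone cannot chelate boron and so stays unactivated.
- After separation from the exo isomer, this Lewis-acid-mediated asymmetric Diels–Alder reaction should give the endo (3S,4R,5S) adduct heptaacetate F2.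
- Methanolysis (K2CO3, MeOH, 0 °C) then leads to 17.

**Step 11.**
- Risk: slow oxidative addition and transmetalation at the doubly ortho-substituted iodide, loss of acetates to the phosphate base, and protodeboronation or oligomerisation of the dienyl boronate.
- The fallback sets out from 8 and comes back at 15.
- It builds the diene in two separate events. First, a ligand-free Heck reaction of 8 with 2-methylbut-3-en-2-ol (Pd(OAc)2, n-Bu4NCl, NaHCO3, DMF, 60 °C) should give (E)-1-{2,4-diacetoxy-3-[(E)-3-hydroxy-3-methylbut-1-en-1-yl]phenyl}-3-(2,4-diacetoxyphenyl)prop-2-en-1-one F3.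
- Second, the tertiary allylic alcohol can eliminate only towards a methyl group. Dehydration with the Burgess reagent (toluene, 50 °C) should therefore give 15.

**Step 12.**
- Risk: base-induced chalcone–flavanone isomerisation, air oxidation of the phenoxides, and oligomerisation of the electron-rich diene during methanolysis and work-up.
- The fallback sets out from 6 and 14 and comes back at 16. It avoids both the acetates and the basic release.
- Compound 6 is coupled with 14 under ordinary aqueous Suzuki–Miyaura conditions (Pd(dppf)Cl2, K2CO3, dioxane/H2O, 70 °C), which MOM ethers tolerate. This should give (E)-3-[2,4-bis(methoxymethoxy)phenyl]-1-{2-hydroxy-4-(methoxymethoxy)-3-[(E)-3-methylbuta-1,3-dien-1-yl]phenyl}prop-2-en-1-one F4.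
- The aryl MOM ethers are then exchanged for silyl ethers with TMSOTf/2,2'-bipyridyl in MeCN at 0 °C, a medium that is neither protic-acidic nor basic. Addition of water then hydrolyses them to 16.

Further compounds
F1 | step 13 | (E)-1-{4-acetoxy-2-hydroxy-3-[(E)-3-methylbut-1-en-1-yl]phenyl}-3-(2,4-diacetoxyphenyl)prop-2-en-1-one | CC(C)/C=C/c1c(OC(C)=O)ccc(C(=O)/C=C/c2ccc(OC(C)=O)cc2OC(C)=O)c1O
F2 | step 13 | endo (3S,4R,5S) adduct heptaacetate (artonin C with all phenols acetylated except the chelated 2-OH of the C4 aroyl ring) | CC1=C[C@H](c2c(OC(C)=O)ccc(C(=O)/C=C/c3ccc(OC(C)=O)cc3OC(C)=O)c2OC(C)=O)[C@H](C(=O)c2ccc(OC(C)=O)c(/C=C/C(C)C)c2O)[C@@H](c2ccc(OC(C)=O)cc2OC(C)=O)C1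
F3 | step 11 | (E)-1-{2,4-diacetoxy-3-[(E)-3-hydroxy-3-methylbut-1-en-1-yl]phenyl}-3-(2,4-diacetoxyphenyl)prop-2-en-1-one | CC(C)(O)/C=C/c1c(OC(C)=O)ccc(C(=O)/C=C/c2ccc(OC(C)=O)cc2OC(C)=O)c1OC(C)=O
F4 | step 12 | (E)-3-[2,4-bis(methoxymethoxy)phenyl]-1-{2-hydroxy-4-(methoxymethoxy)-3-[(E)-3-methylbuta-1,3-dien-1-yl]phenyl}prop-2-en-1-one | CC(=C)/C=C/c1c(OCOC)ccc(C(=O)/C=C/c2ccc(OCOC)cc2OCOC)c1O
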